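**Retrosynthetic overview**
1. Target 13 ⇐ two O-acylations of epoxy diol 8: aryl angelate first, then primary tiglate.
2. 8 ⇐ chlorohydrin triol 7 (Williamson closure of the oxirane, the only ring of the target, formed last) ⇐ borohydride reduction of aryl dioxolanone 6.
3. 6 ⇐ key C8–aryl bond: visible-light photoredox ortho C–H alkylation of phenol 5 with bromodioxolanone 4, anti to the tert-butyl group.
4. 4 ⇐ NBS bromination of cis-dioxolanone 3 ⇐ (S)-3-chlorolactic acid 1 + pivaldehyde 2. The temporary dioxolanone ring is formed first and carries the stereochemical information at its acetal carbon.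

Assumption: (S)-3-chlorolactic acid (the nitric-acid oxidation product of bulk (S)-3-chloropropane-1,2-diol) is bought as the chiral starting material.

**Step 1**
Reactants: 1 (S)-3-chloro-2-hydroxypropanoic acid; 2 pivaldehyde
Product: 3 (2R,5S)-2-tert-butyl-5-(chloromethyl)-1,3-dioxolan-4-one (cis)
Conditions: 2 (1.5 equiv), TsOH·H2O (cat.), H2SO4 (cat.), pentane, reflux, Dean–Stark; cis isomer crystallised (pentane, −78 °C) to >98:2
Reagents that add atoms: none
Why: Seebach acetalisation (self-regeneration of stereocentres) gives mainly the cis-dioxolanone, so the new acetal stereocentre C2 is set by the bought C5 centre (tBu and CH2Cl cis); the trans isomer is removed because it would lead to the enantiomer.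

**Step 2**
Reactants: 3 (2R,5S)-2-tert-butyl-5-(chloromethyl)-1,3-dioxolan-4-one
Product: 4 (2S,5R)-5-bromo-2-tert-butyl-5-(chloromethyl)-1,3-dioxolan-4-one (used crude)
Conditions: NBS (1.1 equiv), AIBN (5 mol%), PhCF3, 80 °C
Reagents that add atoms: N-bromosuccinimide, O=C1CCC(=O)N1Br
Why: Wohl–Ziegler-type radical bromination occurs at the captodative C5–H (α-oxy, α-acyl) rather than the hindered C2–H, as for the lactic acid analogue, with Br entering anti to tBu while C2 keeps the stereochemical information.

**Step 3**
Reactants: 4 (2S,5R)-5-bromo-2-tert-butyl-5-(chloromethyl)-1,3-dioxolan-4-one; 5 4-methoxy-3-methylphenol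
Product: 6 (2R,5S)-2-tert-butyl-5-(chloromethyl)-5-(2-hydroxy-5-methoxy-4-methylphenyl)-1,3-dioxolan-4-one
Conditions: fac-Ir(ppy)3 (1 mol%), 5 (3 equiv), K2HPO4 (2 equiv), degassed MeCN, 450 nm LEDs, 0 °C; chromatography to a single diastereomer
Reagents that add atoms: none
Why: Proposed new method: excited Ir(III) reduces the C–Br bond to the planar 4-oxo-1,3-dioxolan-5-yl radical (electrophilic through the lactone carbonyl, β-chlorine loss slow), which adds to the most activated unhindered position of the phenol (ortho to OH, para to CH3) from the face anti to the tert-butyl group, and Ir(IV) oxidation plus proton loss re-aromatises the ring, so the aryl group takes the place the hydrogen had in 3 (net retention, quaternary C8 set by the acetal centre); the closest known reactions are photoredox C–H alkylation of electron-rich arenes with α-bromocarbonyl compounds and the anti-selective trapping of Seebach dioxolanonyl radicals, not yet shown together for a tertiary radical and a free phenol.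

**Step 4**
Reactants: 6 (2R,5S)-2-tert-butyl-5-(chloromethyl)-5-(2-hydroxy-5-methoxy-4-methylphenyl)-1,3-dioxolan-4-one
Product: 8 2-[(2S)-2-(hydroxymethyl)oxiran-2-yl]-4-methoxy-5-methylphenol, via chlorohydrin triol 7 (not isolated)
Conditions: LiBH4 (2.5 equiv), THF, 0 °C; then 2 M aq NaOH, MeOH, 0 °C, 30 min; NH4Cl to pH 8; used crude
Reagents that add atoms: none
Why: Borohydride reduction of the activated acylal lactone gives triol 7 (the pivaldehyde unit leaves as neopentyl alcohol), and NaOH then closes the oxirane by intramolecular Williamson displacement (3-exo-tet) of the primary chloride by the tertiary alkoxide, which outruns the neopentyl 5-exo attack of the phenoxide and the disfavoured 5-endo epoxide opening; no bond to C8 is broken, so its configuration is kept.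

**Step 5**
Reactants: 8 2-[(2S)-2-(hydroxymethyl)oxiran-2-yl]-4-methoxy-5-methylphenol; 9 angelic acid [(Z)-2-methylbut-2-enoic acid]
Product: 11 2-[(2S)-2-(hydroxymethyl)oxiran-2-yl]-4-methoxy-5-methylphenyl (Z)-2-methylbut-2-enoate, via angeloyl chloride 10 (not isolated)
Conditions: 9 (1.2 equiv), 1-chloro-N,N,2-trimethylprop-1-en-1-amine (1.1 equiv), CH2Cl2, 0 °C, 1 h; solution added to 8, K2CO3 (2.5 equiv), acetone, −10 °C
Reagents that add atoms: 1-chloro-N,N,2-trimethylprop-1-en-1-amine (Ghosez reagent), CC(C)=C(Cl)N(C)C (its chlorine is carried only by 10)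
Why: Phenoxide-selective O-acylation (Schotten–Baumann type): only the phenol is ionised by carbonate, so it outcompetes the neopentyl primary alcohol, and the acid chloride made under neutral Ghosez conditions at 0 °C keeps the Z geometry; C8 is untouched.

**Step 6**
Reactants: 11 2-[(2S)-2-(hydroxymethyl)oxiran-2-yl]-4-methoxy-5-methylphenyl (Z)-2-methylbut-2-enoate; 12 tigloyl chloride [(E)-2-methylbut-2-enoyl chloride]
Product: 13 [(2R)-2-{5-methoxy-4-methyl-2-[(Z)-2-methylbut-2-enoyloxy]phenyl}oxiran-2-yl]methyl (E)-2-methylbut-2-enoate (target)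
Conditions: 12 (1.3 equiv), Et3N (2 equiv), DMAP (5 mol%), CH2Cl2, −20 → 0 °C; Et3N-deactivated silica
Reagents that add atoms: none
Why: DMAP-catalysed acyl chloride esterification of the remaining primary alcohol under cold, mildly basic conditions leaves the epoxide and the aryl angelate intact, and C8 is unchanged (the descriptor becomes R only because CH2O-acyl now outranks the ring CH2).

**Compound list**
1 | (S)-3-chloro-2-hydroxypropanoic acid | O[C@@H](C(=O)O)CCl | starting material
2 | pivaldehyde | CC(C)(C)C=O | starting material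
3 | (2R,5S)-2-tert-butyl-5-(chloromethyl)-1,3-dioxolan-4-one | CC(C)(C)[C@@H]1O[C@H](CCl)C(=O)O1 | intermediate
4 | (2S,5R)-5-bromo-2-tert-butyl-5-(chloromethyl)-1,3-dioxolan-4-one | CC(C)(C)[C@@H]1O[C@](Br)(CCl)C(=O)O1 | intermediate
5 | 4-methoxy-3-methylphenol | COc1ccc(O)cc1C | starting material
6 | (2R,5S)-2-tert-butyl-5-(chloromethyl)-5-(2-hydroxy-5-methoxy-4-methylphenyl)-1,3-dioxolan-4-one | CC(C)(C)[C@@H]1O[C@](c2cc(OC)c(C)cc2O)(CCl)C(=O)O1 | intermediate
7 | (2S)-3-chloro-2-(2-hydroxy-5-methoxy-4-methylphenyl)propane-1,2-diol | OC[C@](O)(CCl)c1cc(OC)c(C)cc1O | intermediate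
8 | 2-[(2S)-2-(hydroxymethyl)oxiran-2-yl]-4-methoxy-5-methylphenol | Oc1cc(C)c(OC)cc1[C@]1(CO)CO1 | intermediate
9 | angelic acid, (Z)-2-methylbut-2-enoic acid | C/C=C(/C)C(=O)O | starting material
10 | angeloyl chloride, (Z)-2-methylbut-2-enoyl chloride | C/C=C(/C)C(Cl)=O | intermediate
11 | 2-[(2S)-2-(hydroxymethyl)oxiran-2-yl]-4-methoxy-5-methylphenyl (Z)-2-methylbut-2-enoate | C/C=C(/C)C(=O)Oc1cc(C)c(OC)cc1[C@]1(CO)CO1 | intermediate
12 | tigloyl chloride, (E)-2-methylbut-2-enoyl chloride | C/C=C(\C)C(Cl)=O | starting material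
13 | [(2R)-2-{5-methoxy-4-methyl-2-[(Z)-2-methylbut-2-enoyloxy]phenyl}oxiran-2-yl]methyl (E)-2-methylbut-2-enoate | C/C=C(/C)C(=O)Oc1cc(C)c(OC)cc1[C@]1(COC(=O)/C(C)=C/C)CO1 | target

**Totals**
Total step count: 6. Longest linear sequence: 6 steps (1 → 13).

**Steps most likely to fail, with fallbacks**

Step 3 (the new C–C bond formation) is the main risk: the hindered captodative radical may add slowly, alkylate oxygen instead of carbon, attack ortho to OMe, or give a poor anti:syn ratio. The fallback uses known ionic chemistry and sets out from bromide 4 together with phenol 5. AgOTf with 2,6-di-tert-butyl-4-methylpyridine in CH2Cl2 at −40 °C ionises the tertiary α-bromo ether to the acyloxocarbenium ion, which the phenol traps ortho to OH in a classical silver-assisted Friedel–Crafts α-oxyalkylation, again anti to the tert-butyl group. It comes back to the route at 6 and makes no compound outside the list (none, F0).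

Step 4 is the second risk, because 8 has a free ortho-phenol next to an acid-labile tertiary benzylic epoxide and may cyclise or rearrange on isolation. The fallback masks the phenol and reverses the order of acylation; it sets out from 6 and comes back at 13. TIPSOTf and 2,6-lutidine give the silyl ether F1. LiBH4 in THF gives the chlorohydrin diol F2, and NaH in THF at 0 °C closes it to the silyl-protected epoxy alcohol F3. Tigloyl chloride 12 with Et3N and DMAP gives the silyl-protected tiglate F4. CsF in MeCN in the presence of angeloyl chloride 10 (fluoride-triggered desilylative acylation) then gives 13 directly, so a free phenol never sits beside the epoxide.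

Step 5 is the third risk: the angelate can leak to the tiglate geometry (Z to E) during activation, and the phenol/alcohol selectivity may be incomplete. The fallback builds the Z alkene on the ester instead of transferring it; it sets out from 8 and comes back at 13. The phenoxide (K2CO3, acetone) is acylated with 2-[bis(2,2,2-trifluoroethoxy)phosphoryl]propanoyl chloride to give the phosphonate aryl ester F5. Tigloylation as in step 6 gives the phosphonate tiglate F6. Still–Gennari olefination with acetaldehyde (KHMDS, 18-crown-6, THF, −78 °C) then forms the Z-trisubstituted enoate kinetically and delivers 13.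

**Further compounds**
F0 | step 3 | none | none
F1 | step 4 | (2R,5S)-2-tert-butyl-5-(chloromethyl)-5-{5-methoxy-4-methyl-2-[tri(propan-2-yl)silyloxy]phenyl}-1,3-dioxolan-4-one | CC(C)(C)[C@@H]1O[C@](c2cc(OC)c(C)cc2O[Si](C(C)C)(C(C)C)C(C)C)(CCl)C(=O)O1
F2 | step 4 | (2S)-3-chloro-2-{5-methoxy-4-methyl-2-[tri(propan-2-yl)silyloxy]phenyl}propane-1,2-diol | OC[C@](O)(CCl)c1cc(OC)c(C)cc1O[Si](C(C)C)(C(C)C)C(C)C
F3 | step 4 | [(2S)-2-{5-methoxy-4-methyl-2-[tri(propan-2-yl)silyloxy]phenyl}oxiran-2-yl]methanol | CC(C)[Si](Oc1cc(C)c(OC)cc1[C@]1(CO)CO1)(C(C)C)C(C)C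
F4 | step 4 | [(2R)-2-{5-methoxy-4-methyl-2-[tri(propan-2-yl)silyloxy]phenyl}oxiran-2-yl]methyl (E)-2-methylbut-2-enoate | CC(C)[Si](Oc1cc(C)c(OC)cc1[C@]1(COC(=O)/C(C)=C/C)CO1)(C(C)C)C(C)C
F5 | step 5 | 2-[(2S)-2-(hydroxymethyl)oxiran-2-yl]-4-methoxy-5-methylphenyl 2-[bis(2,2,2-trifluoroethoxy)phosphoryl]propanoate (epimer mixture at the phosphonate carbon) | CC(C(=O)Oc1cc(C)c(OC)cc1[C@]1(CO)CO1)P(=O)(OCC(F)(F)F)OCC(F)(F)F
F6 | step 5 | [(2R)-2-(2-{2-[bis(2,2,2-trifluoroethoxy)phosphoryl]propanoyloxy}-5-methoxy-4-methylphenyl)oxiran-2-yl]methyl (E)-2-methylbut-2-enoate (epimer mixture at the phosphonate carbon) | CC(C(=O)Oc1cc(C)c(OC)cc1[C@]1(COC(=O)/C(C)=C/C)CO1)P(=O)(OCC(F)(F)F)OCC(F)(F)F
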